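All runs were computed with constants of no real substance.

Count what one turn of the reaction costs before reckoning any time.

| flask | electrophile | nucleophile | free base | remark | time |
|---|---|---|---|---|---|
| autumn | 10 mM | 20 mM | 10 mM | run made earlier |  |
| dawn | 15 mM | 20 mM | 10 mM | run made earlier |  |
| flask | 20 mM | 20.0 mM | 10.0 mM |  | 6.0 h |

| run | time / h | electrophile / % | target / % |
|---|---|---|---|
| autumn | 0.333 | 91.0 | 8.2 |
| autumn | 1.00 | 78.4 | 20.1 |
| autumn | 1.50 | 69.7 | 25.7 |
| autumn | 2.50 | 58.2 | 38.9 |
| autumn | 4.00 | 47.2 | 48.3 |
| autumn | 5.00 | 40.6 | 53.0 |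
| dawn | 0.833 | 81.0 | 16.8 |
| dawn | 1.50 | 72.4 | 25.9 |
| dawn | 2.50 | 63.1 | 33.7 |
| dawn | 3.00 | 59.8 | 36.9 |
| dawn | 4.00 | 52.9 | 43.1 |
| dawn | 5.00 | 51.1 | 46.0 |

(readings scatter by 1 percentage point)

* amount of electrophile in percent of the electrophile charged, at 40 min, 2.0 h and 6.0 h

Suppose each electrophile used takes two nucleophile away: one goes into target, and one is held as protonated nucleophile by the acid set free. The autumn run was charged with twice as much nucleophile as electrophile, so on this supposition the inverse of [electrophile] climbs in a straight line of slope two k, where k is the rate constant.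

Read down the autumn table. The row at 1.00 h gives k = 0.0138 mM⁻¹ h⁻¹, and the row at 5.00 h gives 0.0146 mM⁻¹ h⁻¹. Counting one nucleophile per turn, the same rows give 0.0129 mM⁻¹ h⁻¹ and then 0.0110 mM⁻¹ h⁻¹, a fall, so we keep two per turn. The last dawn row gives 0.0130 mM⁻¹ h⁻¹, and the mean of the two last rows is 0.0138 mM⁻¹ h⁻¹.

On this rule our flask has a floor at 50.0% of its electrophile. The height above the floor, taken as a ratio to [electrophile], decays exponentially with the stall time, which is one over two k times the electrophile charge left over once the nucleophile is paired off: 3.62 h.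

Our own reckoning gives 85.6%, 70.2% and 55.3%. The forecast treats “each electrophile consumed as removing two nucleophiles” and gives 85%, 70% and 54%, a little lower than ours at the first and last times.

The flask gives 85.6%, 70.1% and 54.7%, and the forecast stands.

    electrophile + nucleophile → acid set free + target (k = 0.230 M⁻¹ min⁻¹)
    nucleophile + acid set free ⇌ protonated nucleophile, settled at all times (K = 8400 M⁻¹)
    acid set free + free base ⇌ salt of the base (K = 270 M⁻¹, k = 0.570 M⁻¹ min⁻¹)
    2 free base → homo dimer (k = 0.640 M⁻¹ min⁻¹)
    target ⇌ isomer of the product (K = 0.120, k = 0.00150 min⁻¹)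
    electrophile + acid set free → side product (k = 0.0170 M⁻¹ min⁻¹)

The step from acid set free and free base to salt of the base makes no difference to the electrophile here, and at 6.00 h the flask holds 8.55 mM of protonated nucleophile, far more than the 0.0678 mM of salt of the base. At 60.0 h, which is 16.6 stall times, the rule gives 50.0%, yet the flask holds less electrophile than that, 32.8%, beside 3.61 mM of acid set free.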